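The flavone core is cut at O1–C8a, C4a–C4 and O1–C2, which strips ring C back to an aryne and an arylpropiolic acid. The route exploits the fact that ring A carries O1 (on C8a) and the C4 carbonyl (on C4a) on adjacent carbons next to the C5 oxygen: a 3-alkoxybenzyne inserts into the O–C(acyl) bond of a carboxylic acid with exactly this orientation, and the freed phenoxide then closes ring C on the ynone. The aryne precursor is a 2-silylaryl triflate carrying MOM ethers at the future C5 and C7 oxygens; the acid carries the 4'-oxygen as a benzyl ether. C3 oxidation, MOM removal, 3,7-disulfation and debenzylation finish the synthesis.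

Key step: step 5

Remark on the chemistry: the target is drawn as the free bis(hydrogen sulfate). Aryl hydrogen sulfates are strong acids that desulfate in their own acidity, so the sulfates are carried as potassium salts and the free acid is released only in the last operation, cold.

Step 1
Reactants: 1 phloroglucinol
Product: 2 3,5-bis(methoxymethoxy)phenol
Conditions: MOMCl (2.0 equiv), i-Pr2NEt (2.2 equiv), DMF, 0 °C → rt; chromatography
Reagents that add atoms: chloromethyl methyl ether, COCCl
Why: Williamson-type O-alkylation of the threefold-symmetric triphenol with two equivalents of the chloromethyl ether should give a statistical mixture in which the bis-ether is the main component and separates by polarity from the mono- and tris-ethers; the step sits first, on the cheapest material, where its modest efficiency costs least.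

Step 2
Reactants: 2 3,5-bis(methoxymethoxy)phenol
Product: 3 2-bromo-3,5-bis(methoxymethoxy)phenol
Conditions: NBS (1.0 equiv), i-Pr2NH (10 mol %), CH2Cl2, −78 → 0 °C
Reagents that add atoms: N-bromosuccinimide, O=C1CCC(=O)N1Br
Why: Amine-mediated ortho-bromination of a phenol (electrophilic aromatic substitution): N-bromodiisopropylamine, formed in the flask and hydrogen-bonded to the phenol OH, should deliver bromine to the adjacent carbon, C2 and C6 being equivalent and C4 being flanked by two MOM ethers, so that one monobromide is expected to dominate.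

Step 3
Reactants: 3 2-bromo-3,5-bis(methoxymethoxy)phenol
Product: 6 3,5-bis(methoxymethoxy)-2-(trimethylsilyl)phenyl trifluoromethanesulfonate, via O-trimethylsilyl ether 4 (not isolated), via lithium 2-silylphenoxide 5 (not isolated)
Conditions: HMDS, THF, 65 °C, evaporate; n-BuLi, THF, −100 → −78 °C; Tf2O, −100 °C → rt
Reagents that add atoms: hexamethyldisilazane, C[Si](C)(C)N[Si](C)(C)C; trifluoromethanesulfonic anhydride, O=S(=O)(OS(=O)(=O)C(F)(F)F)C(F)(F)F
Why: O-Silylation followed by bromine–lithium exchange, which at −100 °C is far faster than MOM-directed deprotonation, sets off a 1,3 O→C silyl shift (retro-Brook rearrangement) to the C-silyl phenoxide, which is triflated in the same flask; this is the standard one-pot passage from 2-bromophenols to 2-silylaryl triflates.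

Step 4
Reactants: 7 1-(benzyloxy)-4-iodobenzene; 8 propiolic acid
Product: 9 3-[4-(benzyloxy)phenyl]prop-2-ynoic acid
Conditions: Pd(PPh3)4 (5 mol %), DBU (2.4 equiv), DMSO, 35 °C; cold 1 M HCl work-up
Reagents that add atoms: none
Why: Copper-free Sonogashira coupling: oxidative addition of the aryl iodide to zerovalent palladium is easy near room temperature and the amidine base supplies the acetylide of the propiolate, while the absence of copper salts and of heat should keep the product acid from decarboxylating.

Step 5
Reactants: 6 3,5-bis(methoxymethoxy)-2-(trimethylsilyl)phenyl trifluoromethanesulfonate; 9 3-[4-(benzyloxy)phenyl]prop-2-ynoic acid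
Product: 12 2-[4-(benzyloxy)phenyl]-5,7-bis(methoxymethoxy)-4H-chromen-4-one (4'-benzyloxy-5,7-bis(methoxymethoxy)flavone), via 3,5-bis(methoxymethoxy)benzyne 10 (not isolated), via 2-hydroxyaryl ynone 11 (not isolated)
Conditions: 6 (1.3 equiv), anhydrous CsF (4 equiv), THF, 125 °C, sealed tube
Reagents that add atoms: none
Why: Fluoride attacks silicon and triflate leaves, giving aryne 10, while further fluoride turns acid 9 into its cesium carboxylate. The carboxylate oxygen adds to the aryne carbon that carried the triflate (future C8a); the aryl anion on the neighbouring carbon (future C4a) attacks the acyl carbon to give a four-membered cyclic alkoxide that opens to the 2-acylphenoxide of 11, a net insertion of the aryne into the O–C(acyl) bond. The closest known reaction type is the fluoride-induced aryne insertion into the C–O bond of carboxylic acids, which with arylpropiolic acids runs on to flavones. Ring C then closes by 6-endo-dig oxa-Michael addition of the O1 phenoxide to C2 of the ynone, and the hydrogen fluoride formed at the start protonates C3; no stereocentre is created. The step needs regiocontrol in the capture of the unsymmetrical aryne and 6-endo rather than 5-exo closure: the first is secured by the MOM-oxy group beside the triple bond (future C5 oxygen), whose inductive pull and distortion of the aryne direct the nucleophile to the remote carbon and leave the carbanion next to the oxygen, the second by the polarisation of the ynone, which makes C2 the electrophilic terminus under basic aprotic conditions.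

Step 6
Reactants: 12 2-[4-(benzyloxy)phenyl]-5,7-bis(methoxymethoxy)-4H-chromen-4-one
Product: 15 2-[4-(benzyloxy)phenyl]-3,5,7-trihydroxy-4H-chromen-4-one (4'-O-benzylkaempferol), via 2,3-epoxyflavanone 13 (not isolated), via 3-hydroxyflavone bis-MOM ether 14 (not isolated)
Conditions: DMDO (acetone solution, 3 equiv), CH2Cl2, 0 °C → rt, dark; evaporate; 3 M HCl, MeOH–THF, 50 °C
Reagents that add atoms: dimethyldioxirane, CC1(C)OO1
Why: Dioxirane epoxidation of the C2=C3 enol-ether double bond (concerted oxygen transfer to either face of the flat chromone gives the racemic cis-fused epoxide, whose two stereocentres vanish again), then acid-promoted opening at C2 (cation stabilised by O1 and the aryl group) with loss of the C3 proton to restore the chromone as its 3-hydroxy derivative, and acid-catalysed acetal exchange of both MOM ethers with methanol; the benzyl ether is stable to this acid.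

Step 7
Reactants: 15 2-[4-(benzyloxy)phenyl]-3,5,7-trihydroxy-4H-chromen-4-one
Product: 16 dipotassium 2-[4-(benzyloxy)phenyl]-5-hydroxy-4-oxo-4H-chromene-3,7-diyl bis(sulfate)
Conditions: SO3·pyridine (8 equiv), pyridine, rt → 45 °C; aq KOH to pH 8, 0 °C; Sephadex LH-20
Reagents that add atoms: sulfur trioxide–pyridine complex, O=S(=O)([O-])[n+]1ccccc1; potassium hydroxide, [K+].[OH-]
Why: O-Sulfonation of phenols by an amine–sulfur trioxide complex: the 7-OH and the enolic 3-OH should both react with excess reagent, whereas the 5-OH is tied up in a six-membered hydrogen bond to the C4 carbonyl and is too poor a nucleophile, and the 4'-oxygen is masked as its benzyl ether; neutralisation with KOH gives the stable dipotassium salt.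

Step 8
Reactants: 16 dipotassium 2-[4-(benzyloxy)phenyl]-5-hydroxy-4-oxo-4H-chromene-3,7-diyl bis(sulfate)
Product: 18 kaempferol 3,7-di-O-sulfate (target; free bis(hydrogen sulfate)), via dipotassium kaempferol 3,7-disulfate 17 (not isolated)
Conditions: H2 (1 atm), 10% Pd/C, MeOH–H2O, rt; filter; HCl (2.0 equiv, 1 M aq), 0 °C; C18 desalting (dilute aq HCl, then H2O–MeCN), lyophilise
Reagents that add atoms: none
Why: Catalytic hydrogenolysis of the benzylic C–O bond over palladium on carbon in neutral aqueous methanol leaves aryl sulfate salts and the chromone double bond alone, and cold protonation with two equivalents of mineral acid followed at once by reversed-phase desalting should release the free bis(hydrogen sulfate) before acid-catalysed desulfation can set in.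

Compound list
1 | phloroglucinol (benzene-1,3,5-triol) | Oc1cc(O)cc(O)c1 | starting material
2 | 3,5-bis(methoxymethoxy)phenol | COCOc1cc(O)cc(OCOC)c1 | intermediate
3 | 2-bromo-3,5-bis(methoxymethoxy)phenol | COCOc1cc(O)c(Br)c(OCOC)c1 | intermediate
4 | [2-bromo-3,5-bis(methoxymethoxy)phenoxy]trimethylsilane (formed in the flask) | COCOc1cc(O[Si](C)(C)C)c(Br)c(OCOC)c1 | intermediate
5 | lithium 3,5-bis(methoxymethoxy)-2-(trimethylsilyl)phenolate (formed in the flask) | COCOc1cc([O-])c([Si](C)(C)C)c(OCOC)c1.[Li+] | intermediate
6 | 3,5-bis(methoxymethoxy)-2-(trimethylsilyl)phenyl trifluoromethanesulfonate | COCOc1cc(OCOC)c([Si](C)(C)C)c(OS(=O)(=O)C(F)(F)F)c1 | intermediate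
7 | 1-(benzyloxy)-4-iodobenzene | Ic1ccc(OCc2ccccc2)cc1 | starting material
8 | propiolic acid | C#CC(=O)O | starting material
9 | 3-[4-(benzyloxy)phenyl]prop-2-ynoic acid | OC(=O)C#Cc1ccc(OCc2ccccc2)cc1 | intermediate
10 | 3,5-bis(methoxymethoxy)benzyne (1,2-didehydro-3,5-bis(methoxymethoxy)benzene; formed in the flask) | COCOC1=CC(OCOC)=CC#C1 | intermediate
11 | 3-[4-(benzyloxy)phenyl]-1-[2-hydroxy-4,6-bis(methoxymethoxy)phenyl]prop-2-yn-1-one (formed in the flask as its cesium phenoxide) | O=C(C#Cc1ccc(OCc2ccccc2)cc1)c1c(O)cc(OCOC)cc1OCOC | intermediate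
12 | 2-[4-(benzyloxy)phenyl]-5,7-bis(methoxymethoxy)-4H-chromen-4-one | O=c1cc(-c2ccc(OCc3ccccc3)cc2)oc2cc(OCOC)cc(OCOC)c12 | intermediate
13 | 2,3-epoxy-4'-benzyloxy-5,7-bis(methoxymethoxy)flavanone (racemic; cis-fused oxirane, epoxide oxygen on one face, C2-aryl and C3-H on the other; 2S,3R enantiomer drawn; formed in the flask) | O=C1c2c(OCOC)cc(OCOC)cc2O[C@]2(c3ccc(OCc4ccccc4)cc3)O[C@H]12 | intermediate
14 | 2-[4-(benzyloxy)phenyl]-3-hydroxy-5,7-bis(methoxymethoxy)-4H-chromen-4-one (formed in the flask) | O=c1c(O)c(-c2ccc(OCc3ccccc3)cc2)oc2cc(OCOC)cc(OCOC)c12 | intermediate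
15 | 2-[4-(benzyloxy)phenyl]-3,5,7-trihydroxy-4H-chromen-4-one (4'-O-benzylkaempferol) | O=c1c(O)c(-c2ccc(OCc3ccccc3)cc2)oc2cc(O)cc(O)c12 | intermediate
16 | dipotassium 2-[4-(benzyloxy)phenyl]-5-hydroxy-4-oxo-4H-chromene-3,7-diyl bis(sulfate) | O=c1c(OS(=O)(=O)[O-])c(-c2ccc(OCc3ccccc3)cc2)oc2cc(OS(=O)(=O)[O-])cc(O)c12.[K+].[K+] | intermediate
17 | dipotassium kaempferol 3,7-disulfate (formed in the flask) | O=c1c(OS(=O)(=O)[O-])c(-c2ccc(O)cc2)oc2cc(OS(=O)(=O)[O-])cc(O)c12.[K+].[K+] | intermediate
18 | kaempferol 3,7-di-O-sulfate, 5-hydroxy-2-(4-hydroxyphenyl)-4-oxo-4H-chromene-3,7-diyl bis(hydrogen sulfate) | O=c1c(OS(=O)(=O)O)c(-c2ccc(O)cc2)oc2cc(OS(=O)(=O)O)cc(O)c12 | target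

Total step count: 8. Longest linear sequence: 7 steps (steps 1, 2, 3, 5, 6, 7, 8 from phloroglucinol); the acid branch adds step 4.

Steps most likely to fail

Step 5. The aryl anion may be protonated before it reaches the acyl carbon, which stops the sequence at simple O-arylation. The cesium arylpropiolate may also decarboxylate at 125 °C, or the carboxylate may add at the wrong aryne carbon. The fallback sets out from bromophenol 3 and acid 9 and builds the same C4a–C4 bond by an acyl shift with the regiochemistry fixed by bromine. Carbodiimide esterification (DCC, DMAP cat., CH2Cl2, 0 °C) should give the aryl ester 2-bromo-3,5-bis(methoxymethoxy)phenyl 3-[4-(benzyloxy)phenyl]prop-2-ynoate F1. Bromine–lithium exchange (n-BuLi, THF, −100 °C) should outrun addition to the ynoate at this temperature and is followed by an anionic Fries-type 1,3 O→C acyl shift; aqueous NH4Cl then gives ynone 11. K2CO3 in refluxing acetone closes ring C by 6-endo-dig oxa-Michael addition, and the route is rejoined at flavone 12.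

Step 6. Epoxidation of the electron-poor chromone is slow, so the dioxirane may instead oxidise the benzylic C–H bonds of the 4'-ether or the electron-rich ring A. The epoxide may also rearrange by ring contraction instead of opening cleanly. The fallback sets out from flavone 12 and installs the C3 oxygen by a carbanion route. C3 lithiation with LiN(i-Pr)2 (THF, −78 °C) and trapping with B(OMe)3 should give dimethyl {2-[4-(benzyloxy)phenyl]-5,7-bis(methoxymethoxy)-4-oxo-4H-chromen-3-yl}boronate F2. Oxidation in the same flask (AcOH, 30% H2O2, 0 °C → rt) should give 3-hydroxyflavone 14, where the route is rejoined; 14 is then taken to 15 with HCl in MeOH–THF as in the second half of step 6.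

Step 2. Bromination may occur para to the hydroxyl (C4) or go on to a dibromide, which would cut the supply of the correct regioisomer. The fallback sets out from phenol 2 and replaces electrophilic substitution by directed ortho-metalation, so that silicon is introduced directly.
- Addition to isopropyl isocyanate (Et3N cat., CH2Cl2, rt) should give 3,5-bis(methoxymethoxy)phenyl N-(propan-2-yl)carbamate F3.
- N-Silylation in the flask (TBSOTf, TMEDA, Et2O, 0 °C → rt) gives the N-(tert-butyldimethylsilyl) carbamate F4.
- n-BuLi at −78 °C should lithiate the carbon between the carbamate and the neighbouring MOM ether, which is activated by both directing groups, and TMSCl then gives the N-silyl 2-(trimethylsilyl)aryl carbamate F5.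
- Aqueous work-up cleaves the N–Si bond to 3,5-bis(methoxymethoxy)-2-(trimethylsilyl)phenyl N-(propan-2-yl)carbamate F6.
- DBU and Et2NH (MeCN, 40 °C) release 3,5-bis(methoxymethoxy)-2-(trimethylsilyl)phenol F7 as its amidinium salt, the carbamoyl group leaving as a urea.
- PhNTf2 in the same flask gives the triflate, and the route is rejoined at aryne precursor 6, bypassing 3, 4 and 5.

Further compounds
F1 | step 5 | 2-bromo-3,5-bis(methoxymethoxy)phenyl 3-[4-(benzyloxy)phenyl]prop-2-ynoate | O=C(C#Cc1ccc(OCc2ccccc2)cc1)Oc1cc(OCOC)cc(OCOC)c1Br
F2 | step 6 | dimethyl {2-[4-(benzyloxy)phenyl]-5,7-bis(methoxymethoxy)-4-oxo-4H-chromen-3-yl}boronate | COB(OC)c1c(-c2ccc(OCc3ccccc3)cc2)oc2cc(OCOC)cc(OCOC)c2c1=O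
F3 | step 2 | 3,5-bis(methoxymethoxy)phenyl N-(propan-2-yl)carbamate | CC(C)NC(=O)Oc1cc(OCOC)cc(OCOC)c1
F4 | step 2 | 3,5-bis(methoxymethoxy)phenyl N-(tert-butyldimethylsilyl)-N-(propan-2-yl)carbamate | CC(C)N([Si](C)(C)C(C)(C)C)C(=O)Oc1cc(OCOC)cc(OCOC)c1
F5 | step 2 | 3,5-bis(methoxymethoxy)-2-(trimethylsilyl)phenyl N-(tert-butyldimethylsilyl)-N-(propan-2-yl)carbamate | CC(C)N([Si](C)(C)C(C)(C)C)C(=O)Oc1cc(OCOC)cc(OCOC)c1[Si](C)(C)C
F6 | step 2 | 3,5-bis(methoxymethoxy)-2-(trimethylsilyl)phenyl N-(propan-2-yl)carbamate | CC(C)NC(=O)Oc1cc(OCOC)cc(OCOC)c1[Si](C)(C)C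
F7 | step 2 | 3,5-bis(methoxymethoxy)-2-(trimethylsilyl)phenol | COCOc1cc(O)c([Si](C)(C)C)c(OCOC)c1
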